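(The numbers in the tables stem from a simulated flask on assumed constants, noise included.)

In Wednesday's run the left-handed product stands above the right-handed, 22% against 11% at 40.0 h, so I read these flasks by how the two substrates divide what reacts.

| flask | left-handed substrate | right-handed substrate | partner | free catalyst | remark | time |
|---|---|---|---|---|---|---|
| Thursday's | 0.038 M | 0.038 M | 0.80 equiv | 0.5 mol% | run made earlier |  |
| Wednesday's | 0.15 M | 0.15 M | 0.80 equiv | 0.5 mol% | run made earlier |  |
| Friday's | 0.076 M | 0.076 M | 0.80 equiv | 0.75 mol% | run made earlier |  |
| ash | 0.076 M | 0.076 M | 0.800 equiv | 0.5 mol% |  | 40 h |
| elm | 0.076 M | 0.076 M | 0.800 equiv | 0.5 mol% |  | 150 h |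

- Thursday's (time / h: left-handed product / %, right-handed product / %, left-handed substrate / %): 10.0: 5, 3, 45; 20.0: 10, 1, 41; 30.0: 12, 3, 41; 40.0: 6, 5, 41
- Wednesday's (time / h: left-handed product / %, right-handed product / %, left-handed substrate / %): 3.00: 16, 8, 34; 8.00: 21, 9, 24; 15.0: 25, 11, 25; 40.0: 22, 11, 24
- Friday's (time / h: left-handed product / %, right-handed product / %, left-handed substrate / %): 10.0: 17, 7, 33; 20.0: 17, 7, 30; 30.0: 19, 8, 25; 40.0: 22, 5, 26

(readings scatter by 2 percentage points)

- free catalyst is single-handed; left-handed substrate and right-handed substrate are mirror images of each other, charged as a racemate, each of them at the stated concentration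
- an excess is below zero if the other one leads

* the flask that ends with the higher excess of left-handed product over right-handed product in the product, or "neither" when 2 percentage points or less lies between them (ash / elm / neither)
* excess of left-handed product over right-handed product in the product at the end, ash
* excess of left-handed product over right-handed product in the product at the end, elm

Those last Wednesday readings leave 48.0% of the left-handed substrate and 78.0% of the right-handed, which gives 2.95 as a reading. This number is the selectivity factor: the natural logarithm of the fraction of left-handed substrate left, over that of the fraction of right-handed substrate left. I assume it stays constant while each substrate is consumed in proportion to its own amount.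

Given the fraction of right-handed substrate left, the factor gives the fraction of left-handed left, and the excess is the difference of the two amounts consumed over their sum. Friday's run has the concentration and partner of ash and elm, though with 0.75 mol% of free catalyst against 0.5 mol%. I assume both flasks stop where it did. Its mean right-handed product leaves 86.5% of that substrate, so I reckon 44.2% for each flask.

The forecast gives 42% for ash and 41% for elm, so neither, holding that “The extra time in elm changes nothing”. My figure stands slightly above both.

Ash ends at 44.6% and elm at 44.4%, so the answer is neither.

    partner + free catalyst + right-handed substrate → free catalyst + right-handed product (k = 0.300 L² mol⁻² s⁻¹)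
    partner + free catalyst + left-handed substrate → free catalyst + left-handed product (k = 0.910 L² mol⁻² s⁻¹)
    2 free catalyst → spent catalyst (k = 0.0120 L mol⁻¹ s⁻¹)
    partner → decomposed reagent (k = 8.70 × 10⁻⁶ s⁻¹)
    2 free catalyst ⇌ resting dimer (K = 1400 L mol⁻¹, k = 0.0270 L mol⁻¹ s⁻¹)

At 150 h elm holds 0.0077% of its partner, the limiting reagent, beside 22.2% of the catalyst as free catalyst. Elm's 85% of right-handed substrate left gives, through the factor 2.95, an excess of 43.5%. A neighbouring flask, elm with 3.20 equiv of partner, leaves 40% of right-handed substrate, from which the factor gives 21.7%, and that flask ends at 21.9%.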